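**Strategy**

- Retrosynthesis cuts, in this order: the C=C of the propenal arm (Wittig), the C2–C3 bond of the dihydrofuran ring (carbene C–H insertion), the C3a–C3 aryl–carbon bond (aryl iodide/diazoacetate coupling) and the O1–C2 ether bond (Williamson). This leads back to 5-iodovanillin, veratryl chloride, ethyl diazoacetate and the formyl ylide.
- Enabling feature: C2 is an O-benzylic CH bearing O1 and the 3,4-dimethoxyphenyl ring. C3, bonded to C3a of the benzo ring, carries a CH2OH that is a reduced ester. C2–C3 is therefore the bond made when an aryl(alkoxycarbonyl)carbene on C3a inserts into the OCH2 of an aryl veratryl ether. O1, the C7 methoxy group, C3a and C5 of the benzo ring coincide with OH, OMe, I and CHO of 5-iodovanillin.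
- Forward order: both benzene rings are bought and joined through O1–C2; the carbene carbon is attached at C3a; the dihydrofuran ring closes through C2–C3; the enal chain is added at C5 last.
- Stereochemistry: C2 (R) comes from a chiral dirhodium carboxylate that distinguishes the two enantiotopic benzylic hydrogens. C3 is set by base equilibration of the cis ester to the trans ester under control of C2. The E alkene comes from the stabilised ylide.

Key step: step 4

Assumption: the (S)-configured catalyst Rh2(S-PTTL)4 is taken to select the benzylic hydrogen whose replacement gives 2R; should the sense of induction be the opposite, the mirror-image catalyst Rh2(R-PTTL)4 is used and nothing else changes.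

**Route**

Step 1
Reactants: 1 5-iodovanillin (4-hydroxy-3-iodo-5-methoxybenzaldehyde); 2 3,4-dimethoxybenzyl chloride (veratryl chloride)
Product: 3 4-[(3,4-dimethoxybenzyl)oxy]-3-iodo-5-methoxybenzaldehyde
Conditions: K2CO3, Bu4NI (cat.), DMF, 50 °C
Reagents that add atoms: none
Why: Williamson ether synthesis, in which the phenol (acidified by the para formyl group) is deprotonated by K2CO3 and displaces chloride from the reactive primary benzylic halide despite the two ortho substituents.

Step 2
Reactants: 3 4-[(3,4-dimethoxybenzyl)oxy]-3-iodo-5-methoxybenzaldehyde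
Product: 4 2-{4-[(3,4-dimethoxybenzyl)oxy]-3-iodo-5-methoxyphenyl}-1,3-dioxolane
Conditions: HOCH2CH2OH, pyridinium p-toluenesulfonate (cat.), benzene, reflux, Dean–Stark
Reagents that add atoms: ethylene glycol, OCCO
Why: acid-catalysed acetalisation driven by azeotropic removal of water, with an acid too weak to ionise the veratryl aryl ether; the dioxolane shields the formyl group from the carbene and from hydride later on.

Step 3
Reactants: 4 2-{4-[(3,4-dimethoxybenzyl)oxy]-3-iodo-5-methoxyphenyl}-1,3-dioxolane; 5 ethyl diazoacetate
Product: 6 ethyl 2-diazo-2-{2-[(3,4-dimethoxybenzyl)oxy]-5-(1,3-dioxolan-2-yl)-3-methoxyphenyl}acetate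
Conditions: Pd(PPh3)4 (5 mol %), Ag2CO3 (0.5 equiv), Et3N, toluene, rt
Reagents that add atoms: none
Why: cross-coupling of an aryl iodide with the acidic C–H of a diazoacetate under zerovalent palladium catalysis (oxidative addition, silver-assisted iodide abstraction, deprotonative palladation of ethyl diazoacetate, reductive elimination), run at room temperature so that the diazo group is retained.

Step 4
Reactants: 6 ethyl 2-diazo-2-{2-[(3,4-dimethoxybenzyl)oxy]-5-(1,3-dioxolan-2-yl)-3-methoxyphenyl}acetate
Product: 7 ethyl (2R,3S)-2-(3,4-dimethoxyphenyl)-5-(1,3-dioxolan-2-yl)-7-methoxy-2,3-dihydrobenzofuran-3-carboxylate (cis ester)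
Conditions: Rh2(S-PTTL)4 [dirhodium tetrakis(N-phthaloyl-(S)-tert-leucinate)] (1 mol %), toluene, −78 °C
Reagents that add atoms: none
Why: The dirhodium carboxylate expels N2 from 6 to give a donor/acceptor rhodium carbene at the future C3, and the electrophilic carbene carbon takes up the veratrylic O–CH2 hydrogen and its carbon in a concerted, asynchronous, hydride-transfer-like three-centre transition state that forms C2–C3 and releases the catalyst. The closest known reaction type is the enantioselective intramolecular C–H insertion of 2-(benzyloxy)aryl diazoacetates to cis-2-aryl-2,3-dihydrobenzofuran-3-carboxylates under chiral dirhodium tetracarboxylate catalysis. The dihydrofuran ring closes by 1,5 C–H insertion (five-membered ring, bond C2–C3) onto the pre-existing arene and ether oxygen. C2 is fixed by the chiral N-phthaloyl-tert-leucinate pocket, which selects one of the two enantiotopic benzylic hydrogens, while C3 arises cis as the kinetic outcome of the compact transition state and is left for correction in step 5. The step needs 1,5 site selectivity and enantiotopic C–H discrimination: the ortho tether puts only this CH2 within reach of the carbene and its C–H is the most hydridic in the molecule (alpha to oxygen and to an electron-rich arene), the formyl group is masked so that no carbonyl ylide can form, and toluene at low temperature keeps the insertion concerted so that the catalyst controls the configuration.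

Step 5
Reactants: 7 ethyl (2R,3S)-2-(3,4-dimethoxyphenyl)-5-(1,3-dioxolan-2-yl)-7-methoxy-2,3-dihydrobenzofuran-3-carboxylate
Product: 8 ethyl (2R,3R)-2-(3,4-dimethoxyphenyl)-5-(1,3-dioxolan-2-yl)-7-methoxy-2,3-dihydrobenzofuran-3-carboxylate (trans ester)
Conditions: NaOEt (0.2 equiv), EtOH–THF, 0 °C to rt
Reagents that add atoms: none
Why: base-mediated epimerisation through the ester enolate under thermodynamic control, where reprotonation places the ester trans to the aryl group on the untouched C2; ethoxide matches the ethyl ester, and ring opening by beta-aryloxide loss is the reverse of a disfavoured 5-endo-trig closure.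

Step 6
Reactants: 8 ethyl (2R,3R)-2-(3,4-dimethoxyphenyl)-5-(1,3-dioxolan-2-yl)-7-methoxy-2,3-dihydrobenzofuran-3-carboxylate
Product: 10 (2R,3S)-2-(3,4-dimethoxyphenyl)-3-(hydroxymethyl)-7-methoxy-2,3-dihydrobenzofuran-5-carbaldehyde, via hydroxymethyl dioxolane 9 (not isolated)
Conditions: LiAlH4, THF, 0 °C; then 1 M aq. HCl, THF, rt
Reagents that add atoms: water, O
Why: LiAlH4 reduction of the ester to the primary alcohol followed in the same flask by acid-catalysed hydrolysis of the dioxolane; neither stereocentre is touched, and the C3 descriptor changes from R to S only because CH2OH ranks below C2 whereas CO2Et ranked above it.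

Step 7
Reactants: 10 (2R,3S)-2-(3,4-dimethoxyphenyl)-3-(hydroxymethyl)-7-methoxy-2,3-dihydrobenzofuran-5-carbaldehyde; 11 (triphenylphosphoranylidene)acetaldehyde
Product: 12 4-O-methylbalanophonin, (E)-3-[(2R,3S)-2-(3,4-dimethoxyphenyl)-3-(hydroxymethyl)-7-methoxy-2,3-dihydrobenzofuran-5-yl]prop-2-enal
Conditions: 11 (1.2 equiv), toluene, 80 °C
Reagents that add atoms: none
Why: Wittig olefination with a stabilised formyl ylide, whose reversible addition leads to the E enal; the neutral, weakly basic ylide leaves the free primary alcohol and both stereocentres alone, and a small excess limits a second homologation.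

**Compound list**

1 | 5-iodovanillin (4-hydroxy-3-iodo-5-methoxybenzaldehyde) | COc1cc(C=O)cc(I)c1O | starting material
2 | 3,4-dimethoxybenzyl chloride | COc1ccc(CCl)cc1OC | starting material
3 | 4-[(3,4-dimethoxybenzyl)oxy]-3-iodo-5-methoxybenzaldehyde | COc1cc(C=O)cc(I)c1OCc1ccc(OC)c(OC)c1 | intermediate
4 | 2-{4-[(3,4-dimethoxybenzyl)oxy]-3-iodo-5-methoxyphenyl}-1,3-dioxolane | COc1cc(C2OCCO2)cc(I)c1OCc1ccc(OC)c(OC)c1 | intermediate
5 | ethyl diazoacetate | CCOC(=O)C=[N+]=[N-] | starting material
6 | ethyl 2-diazo-2-{2-[(3,4-dimethoxybenzyl)oxy]-5-(1,3-dioxolan-2-yl)-3-methoxyphenyl}acetate | CCOC(=O)C(=[N+]=[N-])c1cc(C2OCCO2)cc(OC)c1OCc1ccc(OC)c(OC)c1 | intermediate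
7 | ethyl (2R,3S)-2-(3,4-dimethoxyphenyl)-5-(1,3-dioxolan-2-yl)-7-methoxy-2,3-dihydrobenzofuran-3-carboxylate (cis) | CCOC(=O)[C@H]1c2cc(C3OCCO3)cc(OC)c2O[C@H]1c1ccc(OC)c(OC)c1 | intermediate
8 | ethyl (2R,3R)-2-(3,4-dimethoxyphenyl)-5-(1,3-dioxolan-2-yl)-7-methoxy-2,3-dihydrobenzofuran-3-carboxylate (trans) | CCOC(=O)[C@@H]1c2cc(C3OCCO3)cc(OC)c2O[C@H]1c1ccc(OC)c(OC)c1 | intermediate
9 | [(2R,3S)-2-(3,4-dimethoxyphenyl)-5-(1,3-dioxolan-2-yl)-7-methoxy-2,3-dihydrobenzofuran-3-yl]methanol (trans; formed in the flask in step 6) | COc1ccc([C@@H]2Oc3c(OC)cc(C4OCCO4)cc3[C@H]2CO)cc1OC | intermediate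
10 | (2R,3S)-2-(3,4-dimethoxyphenyl)-3-(hydroxymethyl)-7-methoxy-2,3-dihydrobenzofuran-5-carbaldehyde (trans) | COc1ccc([C@@H]2Oc3c(OC)cc(C=O)cc3[C@H]2CO)cc1OC | intermediate
11 | (triphenylphosphoranylidene)acetaldehyde | O=CC=P(c1ccccc1)(c1ccccc1)c1ccccc1 | starting material
12 | 4-O-methylbalanophonin | COc1ccc([C@@H]2Oc3c(OC)cc(/C=C/C=O)cc3[C@H]2CO)cc1OC | target

**Step count**

Total step count: 7. Longest linear sequence: 7 steps (from 5-iodovanillin 1; compounds 2, 5 and 11 are bought).

**Steps most likely to fail**

1. Step 3. Oxidative addition and deprotonative palladation at an iodide flanked by the bulky veratryloxy group may be slow, so that ethyl diazoacetate is lost to palladium-carbene side reactions (dimerisation, migratory insertion) before it couples. Fallback: the aryl–carbon bond and the diazo group are installed separately. Setting out from aryl iodide 4, Negishi coupling with the Reformatsky reagent BrZnCH2CO2Et (Pd2(dba)3, XPhos, THF, 60 °C) should give ethyl 2-{2-[(3,4-dimethoxybenzyl)oxy]-5-(1,3-dioxolan-2-yl)-3-methoxyphenyl}acetate F1. Regitz diazo transfer with 4-acetamidobenzenesulfonyl azide and DBU in MeCN then comes back to the route at diazo ester 6.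

2. Step 4. At the strongly hydride-donating veratrylic C–H the insertion may drift toward a stepwise hydride-transfer and ion-pair collapse, or the carbene may be partly diverted onto the electron-rich veratryl ring, so that enantiotopic discrimination is incomplete and the product is of insufficient enantiomeric purity. Fallback: stereochemical purification through covalent diastereomers, setting out from trans ester 8 of insufficient enantiomeric purity. Saponification (LiOH, THF–H2O, work-up at pH 4 to keep the dioxolane) should give (2R,3R)-2-(3,4-dimethoxyphenyl)-5-(1,3-dioxolan-2-yl)-7-methoxy-2,3-dihydrobenzofuran-3-carboxylic acid F2. Activation with pivaloyl chloride and Et3N gives the mixed pivalic anhydride F3 (not isolated), which acylates (S)-4-benzyl-1,3-oxazolidin-2-one in the presence of LiCl to give the N-acyl oxazolidinone F4. This diastereomer is separated from the one derived from the (2S,3S) acid by chromatography or crystallisation. Reductive cleavage with LiBH4 (THF, a little water, 0 °C) comes back to the route at hydroxymethyl dioxolane 9, which is hydrolysed with aqueous HCl as in step 6.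

3. Step 7. Addition of the stabilised ylide to the electron-rich aryl aldehyde may be sluggish, while the product enal competes for ylide and undergoes a second homologation to the dienal. Fallback: the two carbons are introduced at the ester oxidation level, setting out from hydroxy aldehyde 10. Horner–Wadsworth–Emmons olefination (triethyl phosphonoacetate, LiCl, DBU, MeCN, rt) should give ethyl (E)-3-[(2R,3S)-2-(3,4-dimethoxyphenyl)-3-(hydroxymethyl)-7-methoxy-2,3-dihydrobenzofuran-5-yl]prop-2-enoate F5. Reduction with iBu2AlH (CH2Cl2, −78 °C) gives (E)-3-[(2R,3S)-2-(3,4-dimethoxyphenyl)-3-(hydroxymethyl)-7-methoxy-2,3-dihydrobenzofuran-5-yl]prop-2-en-1-ol F6. MnO2 (CH2Cl2, rt) then oxidises only the allylic alcohol and comes back to the route at target 12.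

**Further compounds**

F1 | step 3 | ethyl 2-{2-[(3,4-dimethoxybenzyl)oxy]-5-(1,3-dioxolan-2-yl)-3-methoxyphenyl}acetate | CCOC(=O)Cc1cc(C2OCCO2)cc(OC)c1OCc1ccc(OC)c(OC)c1
F2 | step 4 | (2R,3R)-2-(3,4-dimethoxyphenyl)-5-(1,3-dioxolan-2-yl)-7-methoxy-2,3-dihydrobenzofuran-3-carboxylic acid | OC(=O)[C@@H]1c2cc(C3OCCO3)cc(OC)c2O[C@H]1c1ccc(OC)c(OC)c1
F3 | step 4 | mixed anhydride of acid F2 with pivalic acid (not isolated) | CC(C)(C)C(=O)OC(=O)[C@@H]1c2cc(C3OCCO3)cc(OC)c2O[C@H]1c1ccc(OC)c(OC)c1
F4 | step 4 | (S)-4-benzyl-3-{[(2R,3R)-2-(3,4-dimethoxyphenyl)-5-(1,3-dioxolan-2-yl)-7-methoxy-2,3-dihydrobenzofuran-3-yl]carbonyl}-1,3-oxazolidin-2-one | O=C1OC[C@H](Cc2ccccc2)N1C(=O)[C@@H]1c2cc(C3OCCO3)cc(OC)c2O[C@H]1c1ccc(OC)c(OC)c1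
F5 | step 7 | ethyl (E)-3-[(2R,3S)-2-(3,4-dimethoxyphenyl)-3-(hydroxymethyl)-7-methoxy-2,3-dihydrobenzofuran-5-yl]prop-2-enoate | COc1ccc([C@@H]2Oc3c(OC)cc(/C=C/C(=O)OCC)cc3[C@H]2CO)cc1OC
F6 | step 7 | (E)-3-[(2R,3S)-2-(3,4-dimethoxyphenyl)-3-(hydroxymethyl)-7-methoxy-2,3-dihydrobenzofuran-5-yl]prop-2-en-1-ol | COc1ccc([C@@H]2Oc3c(OC)cc(/C=C/CO)cc3[C@H]2CO)cc1OC
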